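**Synthesis plan**

Numbering: C1 = CO2H, C2 = CH2, ring = O1–O2–C3–C4=C5–C6, chain C7–C14. Ethyl groups sit on C4, C6 and C10 and a methyl on C8; the target is (3R,6R,8S,10S).
Enabling feature: in the six-membered 3,6-dihydro-1,2-dioxin, O1–O2 is bonded to C3 (H, CH2CO2H) and to the quaternary C6 (Et, C7), with C4=C5 on the opposite edge of the ring. This is the pattern left when O2 adds across the ends of an acyclic C3=C4–C5=C6 diene.
Cuts: C1 goes back to CH2OH, then C3–O2 and C6–O1 are cut together (retro-[4+2]). The (3E,5Z)-diene is cut at C4–Et and C4–C5 (two Negishi couplings on a C4 gem-dibromide made by C3=C4 olefination) and at C6–C7 (alkyne carbocupration). The C7–C14 piece is cut at C8–Me, C8–C9 and C10–Et.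
Forward order: C10–Et and C9–C8, then C8–Me, C7–C6, C5–C4 and C4–Et complete the open chain. The only ring then closes by cycloaddition, and the alcohol-to-acid oxidation ends the route.
Stereochemistry: C10 and C8 come from two catalyst-controlled Zr-catalysed asymmetric carboaluminations. 5Z comes from syn-carbocupration and 3E from trans-selective coupling plus retentive ethylation. Suprafacial O2 addition turns this geometry into the C3/C6 relation (side arm cis to the C6 ethyl), and the sense relative to C8 is secured by separating the two facial adducts.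

Key step: step 9

Assumption: (+)-(NMI)2ZrCl2 is taken to give the (S)-configured 2-alkylalkylalanes needed here, by correlation with the established outcome (−)-catalyst → (R)-2-methylalkan-1-ols. If ethyl transfer followed the opposite sense, the (−)-antipode would be used in step 1.

**Route**

Step 1
Reactants: 1 hex-1-ene; 2 vinyl bromide
Product: 4 (4S)-4-ethyloct-1-ene, via 2-ethylhexylalane 3 (not isolated)
Conditions: Et3Al (1.2 equiv), (+)-(NMI)2ZrCl2 (5 mol %), CH2Cl2, 0 → 23 °C; volatiles removed in vacuo; Zn(OTf)2 (promoter), DMF, 70 °C; then 2 (excess), PdCl2(DPEphos) (3 mol %)/DIBAL-H (6 mol %), DMF, 23 °C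
Reagents that add atoms: triethylaluminium, CC[Al](CC)CC
Why: Zr-catalysed asymmetric carboalumination (ZACA) in a chlorinated solvent follows the acyclic carbometalation path, the chiral neomenthylindenyl zirconocene selects the alkene face so that ethyl reaches C10 with (S) configuration, and the primary alkylalane then undergoes the established Zn(II)-promoted, Pd-catalysed Negishi vinylation without touching the β-stereocentre.

Step 2
Reactants: 4 (4S)-4-ethyloct-1-ene
Product: 6 (2S,4S)-4-ethyl-2-methyloctan-1-ol, via alkyldimethylalane 5 (not isolated)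
Conditions: Me3Al (2 equiv), (+)-(NMI)2ZrCl2 (5 mol %), MAO (cat.), CH2Cl2, 0 → 23 °C; O2, 0 → 23 °C; aqueous work-up; SiO2 chromatography to remove the 2,4-anti isomer
Reagents that add atoms: trimethylaluminium, C[Al](C)C; dioxygen, O=O
Why: A second ZACA reaction (methylalumination) sets C8 under catalyst control, the same catalyst antipode giving the 8,10-syn (2S,4S) isomer, O2 cleaves the C–Al bond without affecting either centre, and removing the anti diastereomer also raises enantiomeric purity because the minor enantiomer of 4 is channelled mainly into that diastereomer (statistical amplification).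

Step 3
Reactants: 6 (2S,4S)-4-ethyl-2-methyloctan-1-ol
Product: 7 (2S,4S)-1-bromo-4-ethyl-2-methyloctane
Conditions: CBr4 (1.2 equiv), PPh3 (1.25 equiv), CH2Cl2, 0 °C
Reagents that add atoms: carbon tetrabromide, BrC(Br)(Br)Br
Why: In the Appel reaction bromide displaces the alkoxyphosphonium ion by SN2 at the primary carbon C7, one atom away from C8, so no stereocentre is involved.

Step 4
Reactants: 7 (2S,4S)-1-bromo-4-ethyl-2-methyloctane; 8 but-1-yne
Product: 12 (1Z,4S,6S)-2,6-diethyl-1-iodo-4-methyldec-1-ene, via alkylmagnesium bromide 9 (not isolated), via alkylcopper 10 (not isolated), via alkenylcopper 11 (not isolated)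
Conditions: Mg, Et2O, reflux; CuBr·SMe2 (1.0 equiv), Et2O/Me2S, −45 °C; 8 (1.3 equiv), −45 → −25 °C; I2 (1.05 equiv), THF, −78 → 0 °C
Reagents that add atoms: iodine, II
Why: In the Normant carbocupration the magnesium-derived alkylcopper adds syn to the terminal alkyne, carbon going to the internal and copper to the terminal position, so C7 and Cu (and, after retentive iodinolysis, C7 and I) are cis and the two similar groups on C6 (ethyl and CH2R) are told apart by the mechanism.

Step 5
Reactants: 13 3-[(tert-butyldimethylsilyl)oxy]propanal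
Product: 14 tert-butyl[(4,4-dibromobut-3-en-1-yl)oxy]dimethylsilane
Conditions: CBr4 (2 equiv), PPh3 (2 equiv), Zn dust (2 equiv), CH2Cl2, 23 °C (ylide pre-formed); then 13, 0 → 23 °C
Reagents that add atoms: carbon tetrabromide, BrC(Br)(Br)Br
Why: The Ramirez (Corey–Fuchs type) dibromo-olefination is a Wittig reaction of the dibromomethylene ylide under neutral conditions, and the zinc variant avoids bromophosphorane by-products that could attack the silyl ether or trigger β-elimination of the β-silyloxy aldehyde.

Step 6
Reactants: 12 (1Z,4S,6S)-2,6-diethyl-1-iodo-4-methyldec-1-ene; 14 tert-butyl[(4,4-dibromobut-3-en-1-yl)oxy]dimethylsilane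
Product: 17 {[(3Z,5Z,8S,10S)-4-bromo-6,10-diethyl-8-methyltetradeca-3,5-dien-1-yl]oxy}(tert-butyl)dimethylsilane, via alkenyllithium 15 (not isolated), via alkenylzinc bromide 16 (not isolated)
Conditions: 12, t-BuLi (2.0 equiv), Et2O, −78 °C; ZnBr2 (1.05 equiv), THF, −78 → 0 °C; 14 (0.95 equiv), PdCl2(DPEphos) (5 mol %), THF, 0 → 23 °C
Reagents that add atoms: none
Why: Iodine–lithium exchange and transmetalation to zinc keep the configuration of the stable β,β-disubstituted alkenyl carbon, and in the Negishi coupling Pd(0) inserts selectively into the less hindered C–Br bond trans to the CH2CH2OTBS chain, so C5 ends up trans to C2 and the wide-bite-angle catalyst stops at mono-substitution.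

Step 7
Reactants: 17 {[(3Z,5Z,8S,10S)-4-bromo-6,10-diethyl-8-methyltetradeca-3,5-dien-1-yl]oxy}(tert-butyl)dimethylsilane
Product: 18 tert-butyldimethyl{[(3E,5Z,8S,10S)-4,6,10-triethyl-8-methyltetradeca-3,5-dien-1-yl]oxy}silane
Conditions: Et2Zn (1.2 equiv), Pd(t-Bu3P)2 (5 mol %), THF, 0 → 23 °C
Reagents that add atoms: diethylzinc, CC[Zn]CC
Why: In this Negishi alkylation of the remaining alkenyl bromide the bulky, electron-rich Pd(t-Bu3P)2 catalyst makes transmetalation and reductive elimination faster than both the π–σ–π isomerisation known for 2-pallada-1,3-dienes and β-hydride loss from Pd–ethyl, so ethyl replaces bromine with retention and the 3E,5Z geometry results.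

Step 8
Reactants: 18 tert-butyldimethyl{[(3E,5Z,8S,10S)-4,6,10-triethyl-8-methyltetradeca-3,5-dien-1-yl]oxy}silane
Product: 19 (3E,5Z,8S,10S)-4,6,10-triethyl-8-methyltetradeca-3,5-dien-1-ol
Conditions: TBAF (1.2 equiv), THF, 0 → 23 °C
Reagents that add atoms: none
Why: Fluoride-driven Si–O cleavage is carried out before the peroxide exists, so the basic fluoride source never meets the base-sensitive C3–H of the dioxin.

Step 9
Reactants: 19 (3E,5Z,8S,10S)-4,6,10-triethyl-8-methyltetradeca-3,5-dien-1-ol
Product: 20 2-{(3R,6R)-4,6-diethyl-6-[(2S,4S)-4-ethyl-2-methyloctyl]-3,6-dihydro-1,2-dioxin-3-yl}ethan-1-ol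
Conditions: O2, tetraphenylporphyrin (1 mol %), visible light (λ > 495 nm), CH2Cl2, −78 °C, stopped before full conversion; chromatographic separation of the two facial adducts
Reagents that add atoms: dioxygen (as singlet oxygen), O=O
Why: Energy transfer from triplet porphyrin generates singlet oxygen, which adds suprafacially across C3 and C6 of the skewed s-cis rotamer of 19 in a concerted, asynchronous [4+2] event that forms both C–O bonds and moves the π bond to C4=C5; the closest known reaction type is the dye-sensitised photooxygenation of acyclic 1,3-dienes with a disubstituted terminus, which gives 3,6-dihydro-1,2-dioxins with a fully substituted peroxy carbon. The only ring, the six-membered 1,2-dioxin, closes by intermolecular [4+2] cycloaddition and not by stepwise cyclisation, so no acid, base or metal meets the new O–O unit. C3 and C6 are fixed relative to each other by the olefin geometry, because in the 3E,5Z diene the CH2CH2OH arm on C3 and the ethyl on C6 are both outside groups and land on the same ring face, which is the 3R,6R/3S,6S relation. The choice of diene face, and with it the relation of this pair to C8, is at best weakly biased by the C8 centre, so both suprafacial adducts are expected and the 3R,6R isomer is taken by chromatography, which the 1,3-relation of C6 and C8 should make feasible. The step needs [4+2] over Schenck ene reaction at the four allylic CH2 groups and no loss of olefin geometry: only H (on C3) and one CH2 (C7) point into the diene cleft, the C4 ethyl clashes with C7 in the s-trans rotamer and so raises the share of the s-cis one, and the porphyrin triplet lies far below a diene triplet, which shuts off energy-transfer E/Z isomerisation. Low temperature, a weakly polar aprotic medium and short irradiation hold back the open perepoxide or zwitterion pathways that lead to ene products or scrambling.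

Step 10
Reactants: 20 2-{(3R,6R)-4,6-diethyl-6-[(2S,4S)-4-ethyl-2-methyloctyl]-3,6-dihydro-1,2-dioxin-3-yl}ethan-1-ol
Product: 22 2-{(3R,6R)-4,6-diethyl-6-[(2S,4S)-4-ethyl-2-methyloctyl]-3,6-dihydro-1,2-dioxin-3-yl}acetic acid, via dioxinylacetaldehyde 21 (not isolated)
Conditions: TEMPO (20 mol %), PhI(OAc)2 (2.5 equiv), MeCN/H2O 1:1, 0 → 23 °C
Reagents that add atoms: water, O
Why: The oxoammonium-mediated TEMPO/PhI(OAc)2 oxidation takes the primary alcohol through aldehyde 21 and its hydrate to the acid in a mildly acidic, metal-free and amine-free medium, which leaves the O–O bond, the hindered C4=C5 olefin and the C3 centre untouched and avoids Kornblum–DeLaMare or E1cB ring opening.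

**Compound list**

1 | hex-1-ene | C=CCCCC | starting material
2 | vinyl bromide (bromoethene) | C=CBr | starting material
3 | diethyl[(2S)-2-ethylhexyl]aluminium | CCCC[C@H](CC)C[Al](CC)CC | intermediate
4 | (4S)-4-ethyloct-1-ene | CCCC[C@H](CC)CC=C | intermediate
5 | [(2S,4S)-4-ethyl-2-methyloctyl]dimethylaluminium | CCCC[C@H](CC)C[C@H](C)C[Al](C)C | intermediate
6 | (2S,4S)-4-ethyl-2-methyloctan-1-ol | CCCC[C@H](CC)C[C@H](C)CO | intermediate
7 | (2S,4S)-1-bromo-4-ethyl-2-methyloctane | CCCC[C@H](CC)C[C@H](C)CBr | intermediate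
8 | but-1-yne | CCC#C | starting material
9 | [(2S,4S)-4-ethyl-2-methyloctyl]magnesium bromide | CCCC[C@H](CC)C[C@H](C)C[Mg]Br | intermediate
10 | [(2S,4S)-4-ethyl-2-methyloctyl]copper(I) | CCCC[C@H](CC)C[C@H](C)C[Cu] | intermediate
11 | [(1Z,4S,6S)-2,6-diethyl-4-methyldec-1-en-1-yl]copper(I) | CCCC[C@H](CC)C[C@H](C)C/C(CC)=C\[Cu] | intermediate
12 | (1Z,4S,6S)-2,6-diethyl-1-iodo-4-methyldec-1-ene | CCCC[C@H](CC)C[C@H](C)C/C(CC)=C\I | intermediate
13 | 3-[(tert-butyldimethylsilyl)oxy]propanal | O=CCCO[Si](C)(C)C(C)(C)C | starting material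
14 | tert-butyl[(4,4-dibromobut-3-en-1-yl)oxy]dimethylsilane | BrC(Br)=CCCO[Si](C)(C)C(C)(C)C | intermediate
15 | [(1Z,4S,6S)-2,6-diethyl-4-methyldec-1-en-1-yl]lithium | CCCC[C@H](CC)C[C@H](C)C/C(CC)=C\[Li] | intermediate
16 | bromo[(1Z,4S,6S)-2,6-diethyl-4-methyldec-1-en-1-yl]zinc | CCCC[C@H](CC)C[C@H](C)C/C(CC)=C\[Zn]Br | intermediate
17 | {[(3Z,5Z,8S,10S)-4-bromo-6,10-diethyl-8-methyltetradeca-3,5-dien-1-yl]oxy}(tert-butyl)dimethylsilane | CCCC[C@H](CC)C[C@H](C)C/C(CC)=C\C(Br)=C\CCO[Si](C)(C)C(C)(C)C | intermediate
18 | tert-butyldimethyl{[(3E,5Z,8S,10S)-4,6,10-triethyl-8-methyltetradeca-3,5-dien-1-yl]oxy}silane | CCCC[C@H](CC)C[C@H](C)C/C(CC)=C\C(CC)=C\CCO[Si](C)(C)C(C)(C)C | intermediate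
19 | (3E,5Z,8S,10S)-4,6,10-triethyl-8-methyltetradeca-3,5-dien-1-ol | CCCC[C@H](CC)C[C@H](C)C/C(CC)=C\C(CC)=C\CCO | intermediate
20 | 2-{(3R,6R)-4,6-diethyl-6-[(2S,4S)-4-ethyl-2-methyloctyl]-3,6-dihydro-1,2-dioxin-3-yl}ethan-1-ol | CCCC[C@H](CC)C[C@H](C)C[C@]1(CC)C=C(CC)[C@@H](CCO)OO1 | intermediate
21 | 2-{(3R,6R)-4,6-diethyl-6-[(2S,4S)-4-ethyl-2-methyloctyl]-3,6-dihydro-1,2-dioxin-3-yl}acetaldehyde | CCCC[C@H](CC)C[C@H](C)C[C@]1(CC)C=C(CC)[C@@H](CC=O)OO1 | intermediate
22 | 2-{(3R,6R)-4,6-diethyl-6-[(2S,4S)-4-ethyl-2-methyloctyl]-3,6-dihydro-1,2-dioxin-3-yl}acetic acid (CNP0179105.1) | CCCC[C@H](CC)C[C@H](C)C[C@]1(CC)C=C(CC)[C@@H](CC(=O)O)OO1 | target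

**Step count**

Total step count: 10.
Longest linear sequence: 9 steps (steps 1–4 and 6–10, from hex-1-ene). Step 5 is the one-step side branch.

**Steps most likely to fail**

**Step 9.** Ene-type hydroperoxidation at the allylic CH2 groups may outrun the cycloaddition. The 5Z geometry may erode through reversible open intermediates. Facial discrimination may be close to nil.
- The fallback gives up singlet oxygen. It sets out from 18 and comes back at 20.
- Silyl ether 18 is used so that the masked hydroxyl cannot capture a cationic intermediate. It is oxygenated with ground-state O2 under radical-cation chain catalysis (tris(4-bromophenyl)aminium hexachloroantimonate (cat.), 2,6-di-tert-butylpyridine, CH2Cl2, −78 °C).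
- The tetra-alkylated diene is oxidised by one electron, captures triplet O2 at a terminus, closes the ring and is reduced by the next diene molecule.
- With no singlet oxygen present the ene channel does not exist, and no s-cis ground-state rotamer is required.
- The closure is stepwise, so stereospecificity is lost. The wanted isomer, tert-butyl(2-{(3R,6R)-4,6-diethyl-6-[(2S,4S)-4-ethyl-2-methyloctyl]-3,6-dihydro-1,2-dioxin-3-yl}ethoxy)dimethylsilane F1, must be separated from its ring stereoisomers.
- HF·pyridine (THF, 0 °C), a non-basic fluoride source, then frees alcohol 20.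

**Step 7.** The C3=C4 geometry may partly invert through π–σ–π isomerisation of the dienylpalladium intermediate. Hydrodebromination may occur through β-hydride loss from Pd–ethyl.
- The fallback makes the C4–ethyl bond on a simple monoene, where that inversion channel is absent, and forms C4–C5 last. It sets out from 14 (with 12 as partner) and comes back at 18.
- Dehydrobromination of 14 (NaHMDS, THF, −78 °C) should give the bromoalkyne [(4-bromobut-3-yn-1-yl)oxy](tert-butyl)dimethylsilane F2.
- Syn-hydroboration with HBBr2·SMe2 (CH2Cl2, 0 °C) gives dibromo[(1Z)-1-bromo-4-{[tert-butyl(dimethyl)silyl]oxy}but-1-en-1-yl]borane F3.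
- F3 is esterified in situ with pinacol to 2-[(1Z)-1-bromo-4-{[tert-butyl(dimethyl)silyl]oxy}but-1-en-1-yl]-4,4,5,5-tetramethyl-1,3,2-dioxaborolane F4, in which boron is trans to the chain.
- Negishi coupling with ethylzinc bromide (Pd(PPh3)4, THF) replaces bromine with retention and gives tert-butyldimethyl{[(3Z)-4-(4,4,5,5-tetramethyl-1,3,2-dioxaborolan-2-yl)hex-3-en-1-yl]oxy}silane F5.
- Suzuki–Miyaura coupling of F5 with iodide 12 (PdCl2(dppf), Cs2CO3, DMF/H2O), retentive in both partners, delivers 18.

**Step 4.** Wurtz coupling may occur during Grignard formation. The β-branched alkylcopper may decompose thermally before it adds, and addition to the alkyne may be sluggish.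
- The fallback fixes the olefin geometry by haloboration instead of carbometalation. It sets out from 7 and 8 and comes back at 12.
- Syn-bromoboration of 8 (BBr3, CH2Cl2, −78 → 23 °C) gives dibromo[(1Z)-2-bromobut-1-en-1-yl]borane F6.
- Pinacol converts F6 into 2-[(1Z)-2-bromobut-1-en-1-yl]-4,4,5,5-tetramethyl-1,3,2-dioxaborolane F7.
- Direct zinc insertion into 7 (Zn dust, cat. I2, DMA, 80 °C) gives bromo[(2S,4S)-4-ethyl-2-methyloctyl]zinc F8.
- Negishi coupling of F8 with F7 (Pd(t-Bu3P)2, THF) replaces bromine with retention. It gives 2-[(1Z,4S,6S)-2,6-diethyl-4-methyldec-1-en-1-yl]-4,4,5,5-tetramethyl-1,3,2-dioxaborolane F9, with C7 cis to boron.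
- Retentive iodinolysis (I2, NaOH, THF/H2O) gives 12.

**Further compounds**

F1 | step 9 | tert-butyl(2-{(3R,6R)-4,6-diethyl-6-[(2S,4S)-4-ethyl-2-methyloctyl]-3,6-dihydro-1,2-dioxin-3-yl}ethoxy)dimethylsilane | CCCC[C@H](CC)C[C@H](C)C[C@]1(CC)C=C(CC)[C@@H](CCO[Si](C)(C)C(C)(C)C)OO1
F2 | step 7 | [(4-bromobut-3-yn-1-yl)oxy](tert-butyl)dimethylsilane | BrC#CCCO[Si](C)(C)C(C)(C)C
F3 | step 7 | dibromo[(1Z)-1-bromo-4-{[tert-butyl(dimethyl)silyl]oxy}but-1-en-1-yl]borane | BrB(Br)/C(Br)=C/CCO[Si](C)(C)C(C)(C)C
F4 | step 7 | 2-[(1Z)-1-bromo-4-{[tert-butyl(dimethyl)silyl]oxy}but-1-en-1-yl]-4,4,5,5-tetramethyl-1,3,2-dioxaborolane | CC1(C)OB(OC1(C)C)/C(Br)=C/CCO[Si](C)(C)C(C)(C)C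
F5 | step 7 | tert-butyldimethyl{[(3Z)-4-(4,4,5,5-tetramethyl-1,3,2-dioxaborolan-2-yl)hex-3-en-1-yl]oxy}silane | CC1(C)OB(OC1(C)C)/C(CC)=C/CCO[Si](C)(C)C(C)(C)C
F6 | step 4 | dibromo[(1Z)-2-bromobut-1-en-1-yl]borane | CC/C(Br)=C/B(Br)Br
F7 | step 4 | 2-[(1Z)-2-bromobut-1-en-1-yl]-4,4,5,5-tetramethyl-1,3,2-dioxaborolane | CC/C(Br)=C/B1OC(C)(C)C(C)(C)O1
F8 | step 4 | bromo[(2S,4S)-4-ethyl-2-methyloctyl]zinc | CCCC[C@H](CC)C[C@H](C)C[Zn]Br
F9 | step 4 | 2-[(1Z,4S,6S)-2,6-diethyl-4-methyldec-1-en-1-yl]-4,4,5,5-tetramethyl-1,3,2-dioxaborolane | CCCC[C@H](CC)C[C@H](C)C/C(CC)=C\B1OC(C)(C)C(C)(C)O1
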